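**Retrosynthetic overview**

1. The target comes from macrocycle 29 by reductive loss of the two C10 sulfonyl groups, Mannich-type α-methylenation of the lactone (C15=C17) and exchange of the C7/C13 silyl ethers for acetates.
2. The 14-membered ring is closed last at C9–C10. The strategy rests on the unit C9–C8(=C19): a 2-substituted allyl inside the ring whose two CH2 termini are interchangeable, so the π-allylpalladium from C9 carbonate 28 gives the same ring, with the exocyclic C8=C19 methylene, whichever terminus the C10 bis(phenylsulfonyl) carbanion attacks.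
3. Carbonate 28 comes from reagent-controlled epoxidation of C3=C4, conjugate reduction of a butenolide (cis C1/C14) and a vinylogous Mukaiyama aldol (C13–C14) between silyloxyfuran 22 and aldehyde 5.
4. Silyloxyfuran 22 comes from Stille union (C1–C2) of stannylbutenolide 8 with allylic acetate 20; 20 is made from geranyl acetate (cleavage to the C7 aldehyde, alkenylchromium addition, CBS reduction for C7). Aldehyde 5 comes from (R)-3-bromo-2-methylpropan-1-ol and bis(phenylsulfonyl)methane.
5. Ring order: lactone ring first (brought in as the butenolide), then the C3–C4 oxirane, then the 14-membered carbocycle.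

Key step: step 19

**Remarks**

- Numbering (cembrane): ring carbons C1–C14; lactone O–C14–C1–C15(=C17)–C16(=O); methyl C18 on C4, methyl C20 on C12, methylene C19 on C8. The target is (1S,3R,4R,7R,12S,13R,14R).
- Assumption: 4-bromofuran-2(5H)-one, (R)-3-bromo-2-methylpropan-1-ol and geranyl acetate are bought.
- Assumption: the BF3-mediated addition of the 4-alkyl-2-silyloxyfuran to the α-methyl aldehyde follows the usual threo (13,14-syn) and Felkin–Anh course.

**Route**

Step 1
Reactants: 1 bis(phenylsulfonyl)methane; 2 (R)-3-bromo-2-methylpropan-1-ol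
Product: 4 (S)-2-methyl-4,4-bis(phenylsulfonyl)butan-1-ol, via sodium bis(phenylsulfonyl)methanide 3 (not isolated)
Conditions: NaH, DMF, 0 °C (1 in twofold excess); then 2, NaI (cat.), 80 °C
Reagents that add atoms: none
Why: SN2 alkylation of the soft bis-sulfonyl carbanion (pKa about 12) at the primary bromide should proceed while the much less acidic hydroxyl stays protonated; the stereocenter (later C12) comes from 2 and is not touched.

Step 2
Reactants: 4 (S)-2-methyl-4,4-bis(phenylsulfonyl)butan-1-ol
Product: 5 (S)-2-methyl-4,4-bis(phenylsulfonyl)butanal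
Conditions: Dess–Martin periodinane, CH2Cl2, 0 °C to rt; used crude
Reagents that add atoms: none
Why: Dess–Martin oxidation of the primary alcohol runs without base, so the α-stereocenter of the aldehyde should not epimerize.

Step 3
Reactants: 6 4-bromofuran-2(5H)-one; 7 hexabutylditin
Product: 8 4-(tributylstannyl)furan-2(5H)-one
Conditions: Pd(PPh3)4 (5 mol%), toluene, 100 °C
Reagents that add atoms: none
Why: Palladium-catalysed stannylation of a vinyl bromide with a distannane (oxidative addition, Sn–Sn transmetalation, reductive elimination) is an established entry to β-stannyl enoates.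

Step 4
Reactants: 9 geranyl acetate
Product: 10 racemic (2E)-6,7-epoxy-3,7-dimethyloct-2-en-1-yl acetate
Conditions: mCPBA (1.0 equiv), CH2Cl2, −20 to 0 °C
Reagents that add atoms: meta-chloroperbenzoic acid, OOC(=O)c1cccc(Cl)c1
Why: Prilezhaev epoxidation should select the electron-rich 6,7-olefin over the 2,3-olefin deactivated by the allylic acetate; the configuration of the oxirane is irrelevant because both its carbons are cleaved apart in step 5.

Step 5
Reactants: 10 racemic (2E)-6,7-epoxy-3,7-dimethyloct-2-en-1-yl acetate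
Product: 12 (2E)-3-methyl-6-oxohex-2-en-1-yl acetate, via diol acetate 11 (not isolated)
Conditions: HIO4·2H2O, THF/H2O, 0 °C
Reagents that add atoms: none
Why: Periodic acid hydrolyses the oxirane and cleaves the resulting glycol (Malaprade cleavage), releasing acetone and leaving the E-trisubstituted olefin and the acetate intact.

Step 6
Reactants: 13 4-methoxybenzyl alcohol; 14 2,3-dibromopropene
Product: 16 2-bromoallyl 4-methoxybenzyl ether, via sodium 4-methoxybenzyl oxide 15 (not isolated)
Conditions: NaH, THF, 0 °C; then 14, Bu4NI (cat.), rt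
Reagents that add atoms: none
Why: Williamson ether synthesis takes place only at the allylic bromide, since the vinylic bromide is inert to SN2 displacement.

Step 7
Reactants: 12 (2E)-3-methyl-6-oxohex-2-en-1-yl acetate; 16 2-bromoallyl 4-methoxybenzyl ether
Product: 17 racemic (2E)-6-hydroxy-7-[(4-methoxybenzyloxy)methyl]-3-methylocta-2,7-dien-1-yl acetate
Conditions: CrCl2 (4 equiv), NiCl2 (2 mol%), DMF, rt; aqueous work-up
Reagents that add atoms: none
Why: Nozaki–Hiyama–Kishi coupling forms the alkenylchromium under nickel catalysis and adds it to the aldehyde only, tolerating the acetate; the carbinol (C7) is racemic here and is set in steps 8 and 9.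

Step 8
Reactants: 17 racemic (2E)-6-hydroxy-7-[(4-methoxybenzyloxy)methyl]-3-methylocta-2,7-dien-1-yl acetate
Product: 18 (2E)-7-[(4-methoxybenzyloxy)methyl]-3-methyl-6-oxoocta-2,7-dien-1-yl acetate
Conditions: Dess–Martin periodinane, CH2Cl2, 0 °C; used promptly
Reagents that add atoms: none
Why: Dess–Martin oxidation of the secondary allylic alcohol gives the α-methylene ketone under neutral conditions that do not trigger conjugate addition to it.

Step 9
Reactants: 18 (2E)-7-[(4-methoxybenzyloxy)methyl]-3-methyl-6-oxoocta-2,7-dien-1-yl acetate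
Product: 19 (2E,6R)-6-hydroxy-7-[(4-methoxybenzyloxy)methyl]-3-methylocta-2,7-dien-1-yl acetate
Conditions: (S)-2-butyl-CBS-oxazaborolidine (20 mol%), catecholborane, toluene, −78 °C
Reagents that add atoms: none
Why: In the Corey–Bakshi–Shibata reduction the α-branched alkenyl group acts as the large substituent, so the (S)-catalyst should deliver hydride to give the (R)-carbinol (C7); catecholborane at −78 °C leaves the olefins and the acetate alone.

Step 10
Reactants: 19 (2E,6R)-6-hydroxy-7-[(4-methoxybenzyloxy)methyl]-3-methylocta-2,7-dien-1-yl acetate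
Product: 20 (2E,6R)-6-(tert-butyldimethylsilyloxy)-7-[(4-methoxybenzyloxy)methyl]-3-methylocta-2,7-dien-1-yl acetate
Conditions: TBSOTf, 2,6-lutidine, CH2Cl2, −78 °C
Reagents that add atoms: tert-butyldimethylsilyl triflate, CC(C)(C)[Si](C)(C)OS(=O)(=O)C(F)(F)F
Why: Silylation with the silyl triflate and a hindered pyridine base is the standard protection of a hindered secondary allylic alcohol and leaves the acetate and the benzyl ether intact.

Step 11
Reactants: 20 (2E,6R)-6-(tert-butyldimethylsilyloxy)-7-[(4-methoxybenzyloxy)methyl]-3-methylocta-2,7-dien-1-yl acetate; 8 4-(tributylstannyl)furan-2(5H)-one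
Product: 21 4-[(2E,6R)-6-(tert-butyldimethylsilyloxy)-7-[(4-methoxybenzyloxy)methyl]-3-methylocta-2,7-dien-1-yl]furan-2(5H)-one
Conditions: Pd2(dba)3 (3 mol%), LiCl (3 equiv), DMF, 40 °C
Reagents that add atoms: none
Why: Stille coupling of an allylic acetate with a vinylstannane via the π-allylpalladium should join C1–C2 at the primary allyl terminus with retention of the E-olefin; the C7 silyl ether and C9 benzyl ether are not leaving groups for zerovalent palladium.

Step 12
Reactants: 21 4-[(2E,6R)-6-(tert-butyldimethylsilyloxy)-7-[(4-methoxybenzyloxy)methyl]-3-methylocta-2,7-dien-1-yl]furan-2(5H)-one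
Product: 22 2-(tert-butyldimethylsilyloxy)-4-[(2E,6R)-6-(tert-butyldimethylsilyloxy)-7-[(4-methoxybenzyloxy)methyl]-3-methylocta-2,7-dien-1-yl]furan
Conditions: TBSOTf, Et3N, CH2Cl2, 0 °C
Reagents that add atoms: tert-butyldimethylsilyl triflate, CC(C)(C)[Si](C)(C)OS(=O)(=O)C(F)(F)F
Why: Soft enolization with O-silylation removes the ring γ-proton, because this gives the aromatic 2-silyloxyfuran in preference to the exocyclic dienol ether.

Step 13
Reactants: 22 2-(tert-butyldimethylsilyloxy)-4-[(2E,6R)-6-(tert-butyldimethylsilyloxy)-7-[(4-methoxybenzyloxy)methyl]-3-methylocta-2,7-dien-1-yl]furan; 5 (S)-2-methyl-4,4-bis(phenylsulfonyl)butanal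
Product: 23 (5R)-5-[(1R,2S)-1-hydroxy-2-methyl-4,4-bis(phenylsulfonyl)butyl]-4-[(2E,6R)-6-(tert-butyldimethylsilyloxy)-7-[(4-methoxybenzyloxy)methyl]-3-methylocta-2,7-dien-1-yl]furan-2(5H)-one
Conditions: BF3·OEt2 (1.1 equiv), CH2Cl2, −78 °C; aq. NaHCO3 work-up
Reagents that add atoms: none
Why: The vinylogous Mukaiyama aldol attacks through furan C5 (C14) in an open transition state; C13 is set by Felkin–Anh addition to the α-methyl aldehyde (12,13-syn) and C14 by the threo preference of Lewis-acid silyloxyfuran additions (13,14-syn).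

Step 14
Reactants: 23 (5R)-5-[(1R,2S)-1-hydroxy-2-methyl-4,4-bis(phenylsulfonyl)butyl]-4-[(2E,6R)-6-(tert-butyldimethylsilyloxy)-7-[(4-methoxybenzyloxy)methyl]-3-methylocta-2,7-dien-1-yl]furan-2(5H)-one
Product: 24 the C13 tert-butyldimethylsilyl ether of 23
Conditions: TBSOTf, 2,6-lutidine, CH2Cl2, −78 to 0 °C
Reagents that add atoms: tert-butyldimethylsilyl triflate, CC(C)(C)[Si](C)(C)OS(=O)(=O)C(F)(F)F
Why: Triflate silylation with a weak hindered base protects the hindered C13 alcohol without deprotonating the epimerizable C14 or the bis-sulfone methine.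

Step 15
Reactants: 24 the C13 tert-butyldimethylsilyl ether of 23
Product: 25 (4S,5R)-5-[(1R,2S)-1-(tert-butyldimethylsilyloxy)-2-methyl-4,4-bis(phenylsulfonyl)butyl]-4-[(2E,6R)-6-(tert-butyldimethylsilyloxy)-7-[(4-methoxybenzyloxy)methyl]-3-methylocta-2,7-dien-1-yl]dihydrofuran-2(3H)-one (cis lactone)
Conditions: [(Ph3P)CuH]6 (excess hydride), degassed toluene, rt; aq. NH4Cl
Reagents that add atoms: none
Why: Copper hydride conjugate reduction delivers hydride to C1 on the face opposite the bulky C14 substituent, which sets C1 cis to C14; isolated olefins are not reduced, and the excess covers protonolysis by the acidic bis-sulfone C–H.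

Step 16
Reactants: 25 the cis lactone described in step 15
Product: 26 (4S,5R)-5-[(1R,2S)-1-(tert-butyldimethylsilyloxy)-2-methyl-4,4-bis(phenylsulfonyl)butyl]-4-[(2E,6R)-6-(tert-butyldimethylsilyloxy)-7-(hydroxymethyl)-3-methylocta-2,7-dien-1-yl]dihydrofuran-2(3H)-one
Conditions: DDQ, CH2Cl2/pH 7 buffer, 0 °C
Reagents that add atoms: none
Why: Oxidative cleavage of the 4-methoxybenzyl ether (benzylic hydride abstraction, then hydrolysis of the hemiacetal) frees the C9 alcohol without touching silyl ethers, lactone or olefins.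

Step 17
Reactants: 26 the C9 allylic alcohol described in step 16
Product: 27 the C9 methyl carbonate of 26
Conditions: ClCO2Me, pyridine, CH2Cl2, 0 °C
Reagents that add atoms: methyl chloroformate, COC(=O)Cl
Why: Acylation of the primary allylic alcohol with a chloroformate is routine, and pyridine is too weak a base to deprotonate the bis-sulfone.

Step 18
Reactants: 27 the C9 methyl carbonate of 26
Product: 28 (4S,5R)-5-[(1R,2S)-1-(tert-butyldimethylsilyloxy)-2-methyl-4,4-bis(phenylsulfonyl)butyl]-4-{[(2R,3R)-3-[(3R)-3-(tert-butyldimethylsilyloxy)-4-(methoxycarbonyloxymethyl)pent-4-en-1-yl]-3-methyloxiran-2-yl]methyl}dihydrofuran-2(3H)-one (seco carbonate; cembrane 1S,3R,4R,7R,12S,13R,14R)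
Conditions: D-fructose-derived Shi ketone (1–3 equiv), KHSO5 (Oxone), NaHCO3, Na2EDTA, MeCN/H2O, pH about 8, 0 °C
Reagents that add atoms: potassium peroxymonosulfate (active salt of Oxone), [K+].[O-]S(=O)(=O)OO
Why: In the Shi epoxidation the chiral dioxirane from the D-fructose ketone transfers oxygen through a spiro transition state to the face of the E-trisubstituted olefin that gives the (3R,4R)-oxirane (reagent control); the electron-rich C3=C4 should react ahead of the 1,1-disubstituted olefin bearing the carbonate, and pH 8 keeps the bis-sulfone protonated and the carbonate intact.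

Step 19
Reactants: 28 the seco carbonate described in step 18
Product: 29 (1S,3R,4R,7R,12S,13R,14R)-7,13-bis(tert-butyldimethylsilyloxy)-3,4-epoxy-10,10-bis(phenylsulfonyl)cembr-8(19)-en-16,14-olide
Conditions: Pd(PPh3)4 (10 mol%), dppe (10 mol%), THF, reflux; 28 added by syringe pump, final 0.002 M
Reagents that add atoms: none
Why: Zerovalent palladium ionizes the primary allylic carbonate to a cationic 2-substituted π-allyl complex of divalent palladium, and the methyl carbonate anion loses CO2 to give methoxide, which deprotonates the C10 bis(phenylsulfonyl)methine (pKa about 12), so no external base meets the lactone or the oxirane. The soft carbanion attacks a CH2 terminus of the allyl on the face opposite palladium, forming C9–C10 and returning zerovalent palladium; the closest known reaction type is the Tsuji–Trost alkylation of bis-sulfonyl carbanions run at high dilution as a carbocyclic macrocyclization. The 14-membered ring closes by a 14-exo attack (palladium leaves outside the ring), and because C9 and C19 are both unsubstituted CH2 groups on C8 the two possible attacks give the same ring with the exocyclic C8=C19 methylene. No stereocenter is created, and C7 next to the allyl keeps its configuration because its silyl ether is not a leaving group. The step needs chemoselective ionization, secured by the carbonate being the only allylic ester (the C7 silyl ether and the non-allylic C3–C4 oxirane are inert to zerovalent palladium), and ring closure over oligomerization, secured by slow addition at high dilution.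

Step 20
Reactants: 29 the bis-sulfone macrocycle described in step 19
Product: 31 (1S,3R,4R,7R,12S,13R,14R)-7,13-bis(tert-butyldimethylsilyloxy)-3,4-epoxycembr-8(19)-en-16,14-olide, via C10 monosulfone 30 (not isolated)
Conditions: sodium amalgam (6% Na), Na2HPO4, MeOH/THF, −20 °C
Reagents that add atoms: none
Why: Reductive desulfonylation by single-electron transfer cleaves the two C–S bonds in turn; C9 and C11 carry no leaving group, so no elimination can follow, and the phosphate buffer protects the lactone and the oxirane.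

Step 21
Reactants: 31 the desulfonylated macrocycle described in step 20
Product: 33 the 15-(dimethylaminomethyl) derivative of 31 (C15 epimers, of no consequence), via lithium lactone enolate 32 (not isolated)
Conditions: LiN(iPr)2, THF, −78 °C; then CH2=NMe2+ I−, −78 to 0 °C
Reagents that add atoms: dimethyl(methylene)ammonium iodide, C=[N+](C)C.[I-]
Why: Mannich reaction of the lithium lactone enolate with the preformed iminium salt introduces the one-carbon unit at C15; C15 is the only enolizable position left in 31.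

Step 22
Reactants: 33 the 15-(dimethylaminomethyl) derivative of 31
Product: 35 (1S,3R,4R,7R,12S,13R,14R)-7,13-bis(tert-butyldimethylsilyloxy)-3,4-epoxycembra-8(19),15(17)-dien-16,14-olide, via trimethylammonium iodide 34 (not isolated)
Conditions: MeI, MeOH, rt; then aq. NaHCO3, CH2Cl2, rt
Reagents that add atoms: none
Why: Quaternization followed by mild-base Hofmann (E1cB) elimination of trimethylamine gives the α-methylene lactone without disturbing C1.

Step 23
Reactants: 35 the bis-silylated α-methylene lactone described in step 22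
Product: 36 (1S,3R,4R,7R,12S,13R,14R)-3,4-epoxy-7,13-dihydroxycembra-8(19),15(17)-dien-16,14-olide
Conditions: HF·pyridine, pyridine, THF, 0 °C to rt
Reagents that add atoms: none
Why: Pyridine-buffered fluoride desilylation removes both secondary silyl ethers under weakly acidic conditions that avoid conjugate addition to the methylene lactone and lactone migration to O13, and that a trisubstituted oxirane should tolerate.

Step 24
Reactants: 36 the diol described in step 23
Product: 37 (1S,3R,4R,7R,12S,13R,14R)-7,13-diacetoxy-3,4-epoxycembra-8(19),15(17)-dien-16,14-olide (CNP0323853.1)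
Conditions: Ac2O, pyridine, DMAP (cat.), CH2Cl2, rt
Reagents that add atoms: acetic anhydride, CC(=O)OC(C)=O
Why: DMAP-catalysed acetylation esterifies both secondary alcohols and is compatible with the oxirane and the methylene lactone.

**Compound list**

1 | bis(phenylsulfonyl)methane | O=S(=O)(CS(=O)(=O)c1ccccc1)c1ccccc1 | starting material
2 | (R)-3-bromo-2-methylpropan-1-ol | C[C@H](CO)CBr | starting material
3 | sodium bis(phenylsulfonyl)methanide | [Na+].O=S(=O)([CH-]S(=O)(=O)c1ccccc1)c1ccccc1 | intermediate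
4 | (S)-2-methyl-4,4-bis(phenylsulfonyl)butan-1-ol | C[C@H](CO)CC(S(=O)(=O)c1ccccc1)S(=O)(=O)c1ccccc1 | intermediate
5 | (S)-2-methyl-4,4-bis(phenylsulfonyl)butanal | C[C@H](C=O)CC(S(=O)(=O)c1ccccc1)S(=O)(=O)c1ccccc1 | intermediate
6 | 4-bromofuran-2(5H)-one | O=C1C=C(Br)CO1 | starting material
7 | hexabutylditin | CCCC[Sn](CCCC)(CCCC)[Sn](CCCC)(CCCC)CCCC | starting material
8 | 4-(tributylstannyl)furan-2(5H)-one | CCCC[Sn](CCCC)(CCCC)C1=CC(=O)OC1 | intermediate
9 | geranyl acetate | CC(C)=CCC/C(C)=C/COC(C)=O | starting material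
10 | racemic (2E)-6,7-epoxy-3,7-dimethyloct-2-en-1-yl acetate | CC1(C)OC1CC/C(C)=C/COC(C)=O | intermediate
11 | (2E)-6,7-dihydroxy-3,7-dimethyloct-2-en-1-yl acetate | CC(C)(O)C(O)CC/C(C)=C/COC(C)=O | intermediate
12 | (2E)-3-methyl-6-oxohex-2-en-1-yl acetate | O=CCC/C(C)=C/COC(C)=O | intermediate
13 | 4-methoxybenzyl alcohol | COc1ccc(CO)cc1 | starting material
14 | 2,3-dibromopropene | C=C(Br)CBr | starting material
15 | sodium 4-methoxybenzyl oxide | [Na+].[O-]Cc1ccc(OC)cc1 | intermediate
16 | 2-bromoallyl 4-methoxybenzyl ether | C=C(Br)COCc1ccc(OC)cc1 | intermediate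
17 | racemic (2E)-6-hydroxy-7-[(4-methoxybenzyloxy)methyl]-3-methylocta-2,7-dien-1-yl acetate | COc1ccc(COCC(=C)C(O)CC/C(C)=C/COC(C)=O)cc1 | intermediate
18 | (2E)-7-[(4-methoxybenzyloxy)methyl]-3-methyl-6-oxoocta-2,7-dien-1-yl acetate | COc1ccc(COCC(=C)C(=O)CC/C(C)=C/COC(C)=O)cc1 | intermediate
19 | (2E,6R)-6-hydroxy-7-[(4-methoxybenzyloxy)methyl]-3-methylocta-2,7-dien-1-yl acetate | COc1ccc(COCC(=C)[C@H](O)CC/C(C)=C/COC(C)=O)cc1 | intermediate
20 | (2E,6R)-6-(tert-butyldimethylsilyloxy)-7-[(4-methoxybenzyloxy)methyl]-3-methylocta-2,7-dien-1-yl acetate | COc1ccc(COCC(=C)[C@H](O[Si](C)(C)C(C)(C)C)CC/C(C)=C/COC(C)=O)cc1 | intermediate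
21 | 4-substituted furan-2(5H)-one from the Stille coupling (side chain as in 20) | COc1ccc(COCC(=C)[C@H](O[Si](C)(C)C(C)(C)C)CC/C(C)=C/CC2=CC(=O)OC2)cc1 | intermediate
22 | 2-(tert-butyldimethylsilyloxy)-4-substituted furan (side chain as in 20) | COc1ccc(COCC(=C)[C@H](O[Si](C)(C)C(C)(C)C)CC/C(C)=C/Cc2coc(O[Si](C)(C)C(C)(C)C)c2)cc1 | intermediate
23 | aldol adduct, (5R)-5-[(1R,2S)-1-hydroxy-2-methyl-4,4-bis(phenylsulfonyl)butyl]butenolide | COc1ccc(COCC(=C)[C@H](O[Si](C)(C)C(C)(C)C)CC/C(C)=C/CC2=CC(=O)O[C@H]2[C@H](O)[C@@H](C)CC(S(=O)(=O)c2ccccc2)S(=O)(=O)c2ccccc2)cc1 | intermediate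
24 | C13 tert-butyldimethylsilyl ether of 23 | COc1ccc(COCC(=C)[C@H](O[Si](C)(C)C(C)(C)C)CC/C(C)=C/CC2=CC(=O)O[C@H]2[C@H](O[Si](C)(C)C(C)(C)C)[C@@H](C)CC(S(=O)(=O)c2ccccc2)S(=O)(=O)c2ccccc2)cc1 | intermediate
25 | (4S,5R) cis lactone with C9 4-methoxybenzyl ether | COc1ccc(COCC(=C)[C@H](O[Si](C)(C)C(C)(C)C)CC/C(C)=C/C[C@H]2CC(=O)O[C@H]2[C@H](O[Si](C)(C)C(C)(C)C)[C@@H](C)CC(S(=O)(=O)c2ccccc2)S(=O)(=O)c2ccccc2)cc1 | intermediate
26 | (4S,5R) cis lactone with free C9 allylic alcohol | OCC(=C)[C@H](O[Si](C)(C)C(C)(C)C)CC/C(C)=C/C[C@H]1CC(=O)O[C@H]1[C@H](O[Si](C)(C)C(C)(C)C)[C@@H](C)CC(S(=O)(=O)c1ccccc1)S(=O)(=O)c1ccccc1 | intermediate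
27 | C9 methyl carbonate of 26 | COC(=O)OCC(=C)[C@H](O[Si](C)(C)C(C)(C)C)CC/C(C)=C/C[C@H]1CC(=O)O[C@H]1[C@H](O[Si](C)(C)C(C)(C)C)[C@@H](C)CC(S(=O)(=O)c1ccccc1)S(=O)(=O)c1ccccc1 | intermediate
28 | seco carbonate with (3R,4R)-oxirane (key-step precursor) | COC(=O)OCC(=C)[C@H](O[Si](C)(C)C(C)(C)C)CC[C@@]1(C)O[C@@H]1C[C@H]1CC(=O)O[C@H]1[C@H](O[Si](C)(C)C(C)(C)C)[C@@H](C)CC(S(=O)(=O)c1ccccc1)S(=O)(=O)c1ccccc1 | intermediate
29 | 10,10-bis(phenylsulfonyl) macrocycle (key-step product) | C=C1CC(S(=O)(=O)c2ccccc2)(S(=O)(=O)c2ccccc2)C[C@H](C)[C@@H](O[Si](C)(C)C(C)(C)C)[C@@H]2OC(=O)C[C@@H]2C[C@H]2O[C@]2(C)CC[C@H]1O[Si](C)(C)C(C)(C)C | intermediate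
30 | 10-(phenylsulfonyl) macrocycle (C10 epimers) | C=C1CC(S(=O)(=O)c2ccccc2)C[C@H](C)[C@@H](O[Si](C)(C)C(C)(C)C)[C@@H]2OC(=O)C[C@@H]2C[C@H]2O[C@]2(C)CC[C@H]1O[Si](C)(C)C(C)(C)C | intermediate
31 | 7,13-bis(silyloxy)-3,4-epoxycembr-8(19)-en-16,14-olide | C=C1CCC[C@H](C)[C@@H](O[Si](C)(C)C(C)(C)C)[C@@H]2OC(=O)C[C@@H]2C[C@H]2O[C@]2(C)CC[C@H]1O[Si](C)(C)C(C)(C)C | intermediate
32 | lithium enolate of 31 | C=C1CCC[C@H](C)[C@@H](O[Si](C)(C)C(C)(C)C)[C@@H]2OC([O-])=C[C@@H]2C[C@H]2O[C@]2(C)CC[C@H]1O[Si](C)(C)C(C)(C)C.[Li+] | intermediate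
33 | 15-(dimethylaminomethyl) lactone (C15 epimers) | C=C1CCC[C@H](C)[C@@H](O[Si](C)(C)C(C)(C)C)[C@@H]2OC(=O)C(CN(C)C)[C@@H]2C[C@H]2O[C@]2(C)CC[C@H]1O[Si](C)(C)C(C)(C)C | intermediate
34 | 15-(trimethylammoniomethyl) lactone iodide | C=C1CCC[C@H](C)[C@@H](O[Si](C)(C)C(C)(C)C)[C@@H]2OC(=O)C(C[N+](C)(C)C)[C@@H]2C[C@H]2O[C@]2(C)CC[C@H]1O[Si](C)(C)C(C)(C)C.[I-] | intermediate
35 | 7,13-bis(silyloxy)-3,4-epoxycembra-8(19),15(17)-dien-16,14-olide | C=C1CCC[C@H](C)[C@@H](O[Si](C)(C)C(C)(C)C)[C@@H]2OC(=O)C(=C)[C@@H]2C[C@H]2O[C@]2(C)CC[C@H]1O[Si](C)(C)C(C)(C)C | intermediate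
36 | 3,4-epoxy-7,13-dihydroxycembra-8(19),15(17)-dien-16,14-olide | C=C1CCC[C@H](C)[C@@H](O)[C@@H]2OC(=O)C(=C)[C@@H]2C[C@H]2O[C@]2(C)CC[C@H]1O | intermediate
37 | (1S,3R,4R,7R,12S,13R,14R)-7,13-diacetoxy-3,4-epoxycembra-8(19),15(17)-dien-16,14-olide | C=C1CCC[C@H](C)[C@@H](OC(C)=O)[C@@H]2OC(=O)C(=C)[C@@H]2C[C@H]2O[C@]2(C)CC[C@H]1OC(C)=O | target

**Step count and risks**

Total steps: 24. Longest linear sequence: 20 steps (from geranyl acetate 9: steps 4, 5, 7 to 24).

Steps most likely to fail:

1. Step 19 (macrocyclization). Intermolecular alkylation may outrun ring closure and give oligomers, or the π-allyl may lose a β-hydrogen to a diene while the carbanion concentration is low. Fallback without palladium, setting out from 26: Shi epoxidation under the conditions of step 18 should give the epoxy allylic alcohol F1. Appel bromination (CBr4, PPh3, 2,6-lutidine, CH2Cl2, 0 °C) then gives the allylic bromide F2. Slow addition of F2 to Cs2CO3 in DMF (0.002 M, rt) closes C9–C10 by direct intramolecular alkylation of the bis-sulfonyl carbanion; SN2 and SN2′ attack give the same ring for the same symmetry reason. The route is rejoined at 29.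

2. Step 13 (vinylogous aldol). Facial discrimination at furan C5 in the open transition state may be eroded by the 4-substituent, so that C14 forms as a mixture. Fallback that sets C14 by hydride reduction instead, setting out from 23 carried on as the mixture of C14 epimers: silylation as in step 14 gives 24 together with its C14 epimer F3. TBSOTf/Et3N (CH2Cl2, 0 °C) converts both into one 2-silyloxyfuran F4, in which C14 is planar. Dimethyldioxirane (1 equiv, acetone/CH2Cl2, −78 °C) oxidizes the electron-rich furan to the γ-hydroxybutenolide F5. Luche reduction (NaBH4, CeCl3, MeOH, −78 °C) of its open keto-acid form under Felkin–Anh control by the C13 silyloxy group, then lactonization on mild acidification, should return the 13,14-syn butenolide. The route is rejoined at 24.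

3. Step 11 (Stille coupling). Transmetalation from the electron-poor stannane may be slow, leaving the π-allyl time to scramble olefin geometry or the skipped diene time to move into conjugation. Fallback that brings the lactone in as a furan, setting out from 20: Negishi coupling with 3-furylzinc chloride (from 3-bromofuran, n-BuLi, −78 °C, then ZnCl2) and Pd(PPh3)4 in THF gives the 3-substituted furan F6. C–H borylation at the unhindered C5 ([Ir(OMe)(cod)]2, 4,4′-di-tert-butylbipyridine, B2pin2, THF, rt) gives the furyl boronate F7. Oxidation (NaBO3·4H2O, THF/H2O) and Et3N-mediated tautomerization give the butenolide. The route is rejoined at 21.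

**Further compounds**

F1 | step 19 | epoxy allylic alcohol (C9 OH analogue of 28) | OCC(=C)[C@H](O[Si](C)(C)C(C)(C)C)CC[C@@]1(C)O[C@@H]1C[C@H]1CC(=O)O[C@H]1[C@H](O[Si](C)(C)C(C)(C)C)[C@@H](C)CC(S(=O)(=O)c1ccccc1)S(=O)(=O)c1ccccc1
F2 | step 19 | C9 allylic bromide analogue of 28 | BrCC(=C)[C@H](O[Si](C)(C)C(C)(C)C)CC[C@@]1(C)O[C@@H]1C[C@H]1CC(=O)O[C@H]1[C@H](O[Si](C)(C)C(C)(C)C)[C@@H](C)CC(S(=O)(=O)c1ccccc1)S(=O)(=O)c1ccccc1
F3 | step 13 | C14 epimer of 24 | COc1ccc(COCC(=C)[C@H](O[Si](C)(C)C(C)(C)C)CC/C(C)=C/CC2=CC(=O)O[C@@H]2[C@H](O[Si](C)(C)C(C)(C)C)[C@@H](C)CC(S(=O)(=O)c2ccccc2)S(=O)(=O)c2ccccc2)cc1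
F4 | step 13 | 2-silyloxyfuran from 24 and F3 | COc1ccc(COCC(=C)[C@H](O[Si](C)(C)C(C)(C)C)CC/C(C)=C/Cc2cc(O[Si](C)(C)C(C)(C)C)oc2[C@H](O[Si](C)(C)C(C)(C)C)[C@@H](C)CC(S(=O)(=O)c2ccccc2)S(=O)(=O)c2ccccc2)cc1
F5 | step 13 | γ-hydroxybutenolide (C14 hemiketal) | COc1ccc(COCC(=C)[C@H](O[Si](C)(C)C(C)(C)C)CC/C(C)=C/CC2=CC(=O)OC2(O)[C@H](O[Si](C)(C)C(C)(C)C)[C@@H](C)CC(S(=O)(=O)c2ccccc2)S(=O)(=O)c2ccccc2)cc1
F6 | step 11 | 3-substituted furan (side chain as in 20) | COc1ccc(COCC(=C)[C@H](O[Si](C)(C)C(C)(C)C)CC/C(C)=C/Cc2ccoc2)cc1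
F7 | step 11 | 4-substituted furan-2-ylboronic acid pinacol ester | COc1ccc(COCC(=C)[C@H](O[Si](C)(C)C(C)(C)C)CC/C(C)=C/Cc2coc(B3OC(C)(C)C(C)(C)O3)c2)cc1
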